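**Retrosynthetic overview**
1. Acetylation and desilylation lead back from the target to the 2'-O-TBS 4-alkylcyclopenta[c]pyran-7-carbaldehyde.
2. The feature used: the five-membered ring (C4a, C5, C6, C7, C7a) shares only the C4a–C7a bond with the pyran ring. C7 carries CHO, so it is the α-carbon of an acetaldehyde arm on C7a, and C5–C6 is a two-carbon arm on the pyran γ-carbon C4a. Cutting C6–C7 therefore leaves a monocyclic pyran with the formyl carbon already in place.
3. The nucleophilic arm is a silyl enol ether and the electrophilic arm is a (Z)-2-ethoxyvinyl carbinol. The carbinol comes from a 3,5-disubstituted 4H-pyran-4-one and (Z)-2-ethoxyvinyllithium.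
4. The pyranone comes from an acyclic ketone and two ethyl formate units. The ketone comes from a 3,3-dimethoxypropyl Grignard reagent and an aldehyde made from geranial by asymmetric allylboration, which sets the only stereocentre.
5. Ring order: the pyran ring forms first (step 7) and the five-membered ring second (step 11).

Key step: step 11

Remark: geranial is taken as the purchased pure E isomer; locants C1–C7a are those of cyclopenta[c]pyran and are also used for the matching atoms of the monocyclic precursors (pyranone C4 = C4a, C3 = C7a, C5 = C4), and C2' is the side-chain carbinol carbon.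

**Step 1**
Reactants: 1 geranial; 2 allylmagnesium bromide
Product: 5 (4S,5E)-6,10-dimethylundeca-1,5,9-trien-4-ol, via B-allyldiisopinocampheylborane 3 (not isolated), via homoallyl diisopinocampheylborinate 4 (not isolated)
Conditions: 2, (−)-Ipc2BOMe [derived from (+)-α-pinene], Et2O, −78 °C to rt; 1, −78 °C; 3 M NaOH, 30% H2O2, 0 °C to rt
Reagents that add atoms: none
Why: Brown asymmetric allylboration, in which the (+)-α-pinene-derived allylborane delivers allyl in a 1,2 sense through a chair Zimmerman–Traxler transition state to the Si face of the enal carbonyl, which should set C2' as S (the sense known for aldehydes whose substituent outranks allyl, such as benzaldehyde and other enals).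

**Step 2**
Reactants: 5 (4S,5E)-6,10-dimethylundeca-1,5,9-trien-4-ol
Product: 6 (4S,5E)-4-(tert-butyldimethylsilyloxy)-6,10-dimethylundeca-1,5,9-triene
Conditions: TBSCl, imidazole, DMF, rt
Reagents that add atoms: tert-butyldimethylsilyl chloride, CC(C)(C)[Si](C)(C)Cl
Why: Imidazole-promoted O-silylation of a secondary allylic alcohol breaks no bond at the stereocentre, so the S configuration is kept.

**Step 3**
Reactants: 6 (4S,5E)-4-(tert-butyldimethylsilyloxy)-6,10-dimethylundeca-1,5,9-triene
Product: 8 (4S,5E)-4-(tert-butyldimethylsilyloxy)-6,10-dimethylundeca-5,9-dien-1-ol, via B-alkyl-9-BBN adduct 7 (not isolated)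
Conditions: 9-BBN, THF, 0 °C to rt; NaOH, 30% H2O2, 0 °C
Reagents that add atoms: hydrogen peroxide, OO
Why: In this hydroboration–oxidation, 9-BBN adds anti-Markovnikov to the monosubstituted alkene far faster than to the two trisubstituted alkenes, and alkaline peroxide replaces boron by hydroxyl.

**Step 4**
Reactants: 8 (4S,5E)-4-(tert-butyldimethylsilyloxy)-6,10-dimethylundeca-5,9-dien-1-ol
Product: 9 (4S,5E)-4-(tert-butyldimethylsilyloxy)-6,10-dimethylundeca-5,9-dienal
Conditions: TEMPO (cat.), PhI(OAc)2, CH2Cl2, rt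
Reagents that add atoms: none
Why: Oxoammonium (TEMPO) oxidation of a primary alcohol stops at the aldehyde and leaves the alkenes and the silyl ether untouched.

**Step 5**
Reactants: 9 (4S,5E)-4-(tert-butyldimethylsilyloxy)-6,10-dimethylundeca-5,9-dienal; 10 3-bromo-1,1-dimethoxypropane
Product: 12 (7S,8E)-7-(tert-butyldimethylsilyloxy)-1,1-dimethoxy-9,13-dimethyltetradeca-8,12-dien-4-ol (mixture of C4 epimers), via 3,3-dimethoxypropylmagnesium bromide 11 (not isolated)
Conditions: 10, Mg, THF, ≤25 °C; 9, −78 to 0 °C; sat. aq. NH4Cl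
Reagents that add atoms: none
Why: In this Grignard addition to an aldehyde, the acetal-bearing reagent is kept at or below room temperature to avoid 1,3-elimination to a cyclopropyl ether, and the unselective new carbinol centre is erased in step 6.

**Step 6**
Reactants: 12 (7S,8E)-7-(tert-butyldimethylsilyloxy)-1,1-dimethoxy-9,13-dimethyltetradeca-8,12-dien-4-ol
Product: 13 (7S,8E)-7-(tert-butyldimethylsilyloxy)-1,1-dimethoxy-9,13-dimethyltetradeca-8,12-dien-4-one
Conditions: nPr4N[RuO4] (cat.), NMO, 4 Å MS, CH2Cl2, rt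
Reagents that add atoms: none
Why: Ley–Griffith oxidation of a secondary alcohol runs under neutral conditions that the acetal, the silyl ether and the trisubstituted alkenes tolerate.

**Step 7**
Reactants: 13 (7S,8E)-7-(tert-butyldimethylsilyloxy)-1,1-dimethoxy-9,13-dimethyltetradeca-8,12-dien-4-one; 14 ethyl formate
Product: 16 3-(2,2-dimethoxyethyl)-5-[(2S,3E)-2-(tert-butyldimethylsilyloxy)-4,8-dimethylnona-3,7-dienyl]-4H-pyran-4-one, via bis(hydroxymethylene) ketone 15 (not isolated)
Conditions: NaH (excess), 14 (excess), EtOH (cat.), THF, 0 to 40 °C; AcOH; crude 15, PPTS (cat.), 4 Å MS, CH2Cl2, rt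
Reagents that add atoms: none
Why: A double crossed Claisen formylation at both α-methylene groups (the second being the NaH-mediated acylation of a β-dicarbonyl enolate at its α' carbon, with both monoformyl isomers converging on 15) is followed by acid-catalysed cyclodehydration of the 1,3,5-tricarbonyl system, the classical route from dialkyl ketones to 3,5-dialkyl-4-pyranones, and the sieves take up the water so that the acetal stays.

**Step 8**
Reactants: 16 3-(2,2-dimethoxyethyl)-5-[(2S,3E)-2-(tert-butyldimethylsilyloxy)-4,8-dimethylnona-3,7-dienyl]-4H-pyran-4-one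
Product: 17 2-{4-oxo-5-[(2S,3E)-2-(tert-butyldimethylsilyloxy)-4,8-dimethylnona-3,7-dienyl]-4H-pyran-3-yl}acetaldehyde
Conditions: PPTS (cat.), acetone–H2O 10:1, 45 °C; used without delay
Reagents that add atoms: water, O
Why: Mild acid-catalysed hydrolysis cleaves an unhindered dimethyl acetal under conditions that a secondary TBS ether and the 4-pyranone should withstand.

**Step 9**
Reactants: 17 2-{4-oxo-5-[(2S,3E)-2-(tert-butyldimethylsilyloxy)-4,8-dimethylnona-3,7-dienyl]-4H-pyran-3-yl}acetaldehyde
Product: 18 3-[2-(triisopropylsilyloxy)vinyl]-5-[(2S,3E)-2-(tert-butyldimethylsilyloxy)-4,8-dimethylnona-3,7-dienyl]-4H-pyran-4-one (E/Z mixture at the enol ether expected, both isomers usable)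
Conditions: TIPSOTf, Et3N, CH2Cl2, −78 to 0 °C; sat. aq. NaHCO3
Reagents that add atoms: triisopropylsilyl triflate, CC(C)[Si](OS(=O)(=O)C(F)(F)F)(C(C)C)C(C)C
Why: In this soft enolisation–silylation, the methylene between the formyl group and the pyranone C=C is acidic and should give the conjugated silyl enol ether, while any O-silylation of the pyranone carbonyl is reversible and is undone by the bicarbonate work-up.

**Step 10**
Reactants: 18 3-[2-(triisopropylsilyloxy)vinyl]-5-[(2S,3E)-2-(tert-butyldimethylsilyloxy)-4,8-dimethylnona-3,7-dienyl]-4H-pyran-4-one; 19 (Z)-1-bromo-2-ethoxyethene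
Product: 21 4-[(Z)-2-ethoxyvinyl]-3-[2-(triisopropylsilyloxy)vinyl]-5-[(2S,3E)-2-(tert-butyldimethylsilyloxy)-4,8-dimethylnona-3,7-dienyl]-4H-pyran-4-ol (mixture of C4a epimers), via (Z)-2-ethoxyvinyllithium 20 (not isolated)
Conditions: 19, n-BuLi, Et2O, −78 °C; 18, THF, −78 °C; H2O quench; extracted under basic conditions and used crude
Reagents that add atoms: none
Why: Bromine–lithium exchange with retention gives the configurationally stable vinyllithium, which adds 1,2 to the pyranone carbonyl as organolithium and Grignard reagents do in the classical pyranone-to-pyrylium sequence; the unselective C4a centre is erased in step 11 and the basic work-up protects the acid-labile carbinol.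

**Step 11**
Reactants: 21 4-[(Z)-2-ethoxyvinyl]-3-[2-(triisopropylsilyloxy)vinyl]-5-[(2S,3E)-2-(tert-butyldimethylsilyloxy)-4,8-dimethylnona-3,7-dienyl]-4H-pyran-4-ol
Product: 25 4-[(2S,3E)-2-(tert-butyldimethylsilyloxy)-4,8-dimethylnona-3,7-dienyl]cyclopenta[c]pyran-7-carbaldehyde, via trimethylsilyl ether 22 (not isolated), via ethoxyvinylpyrylium triflate 23 (not isolated), via 6-ethoxy-6,7-dihydro aldehyde 24 (not isolated)
Conditions: TMSOTf (2.5 equiv), 2,6-lutidine (4 equiv), CH2Cl2, −78 to 0 °C; sat. aq. NaHCO3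
Reagents that add atoms: none
Why: Proposed new method: TMSOTf silylates the tertiary hydroxyl (22) and a second equivalent carries the oxygen off as hexamethyldisiloxane, leaving pyrylium triflate 23, whose charge reaches C6 through the ethoxyvinyl group (O-ethyl oxocarbenium form with C4a=C5); the enol ether carbon C7 adds to C6, the silyl group leaves the formyl oxygen as TIPSOTf to give 24, and silyl triflate with lutidine then removes the C6 ethoxy group and the acidic C7 proton, so that C6=C7 completes the 10π cyclopenta[c]pyran. The closest known reaction types are the Mukaiyama-type addition of silyl enol ethers to oxocarbenium ions, the ionisation of 2-ethoxyvinyl carbinols used for two-carbon aldehyde homologation, and the addition–elimination of carbon nucleophiles at the alkoxy carbon of 4-(2-alkoxyvinyl)pyrylium salts in polymethine dye synthesis, but their union in a ring closure on a 4H-pyran-4-ol has not been shown. The five-membered ring (C4a–C5–C6–C7–C7a) closes in the 5-(enolexo)-exo-trig mode, and the low C4a–C5 and C5–C6 bond orders of the cation allow the rotations that bring C6 next to C7 whatever the Z geometry of 21. No stereocentre is created in the product, because both C4a epimers of 21 give the same planar cation, the C6 and C7 centres of 24 vanish on elimination, and the S centre at C2' takes no part. Regioselectivity rests on the polarity of the arms, since C7 is the only nucleophilic carbon and C6 is the only cationic carbon it can reach (C1, C3 and C4a are out of range for a viable ring), so a 5-formyl isomer cannot arise. Chemoselectivity needs the carbinol to ionise before the allylic silyl ether or the enol ether is attacked, which the much greater stability of the pyrylium ion, the aprotic lutidine buffer and the low temperature should secure.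

**Step 12**
Reactants: 25 4-[(2S,3E)-2-(tert-butyldimethylsilyloxy)-4,8-dimethylnona-3,7-dienyl]cyclopenta[c]pyran-7-carbaldehyde
Product: 26 4-[(2S,3E)-2-hydroxy-4,8-dimethylnona-3,7-dienyl]cyclopenta[c]pyran-7-carbaldehyde
Conditions: nBu4NF, AcOH (1:1), THF, 0 °C to rt
Reagents that add atoms: none
Why: Fluoride cleaves the Si–O bond without touching the C–O bond, so the configuration is kept, and the acetic acid buffer keeps the medium from opening the base-sensitive formyl-conjugated pyran.

**Step 13**
Reactants: 26 4-[(2S,3E)-2-hydroxy-4,8-dimethylnona-3,7-dienyl]cyclopenta[c]pyran-7-carbaldehyde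
Product: 27 (2S,3E)-1-(7-formylcyclopenta[c]pyran-4-yl)-4,8-dimethylnona-3,7-dien-2-yl acetate
Conditions: Ac2O, Et3N, DMAP (cat.), CH2Cl2, 0 °C
Reagents that add atoms: acetic anhydride, CC(=O)OC(C)=O
Why: DMAP-catalysed acyl transfer acylates the secondary allylic alcohol at oxygen with retention and should give the target as the S enantiomer.

**Compound list**
1 | geranial, (2E)-3,7-dimethylocta-2,6-dienal | O=C/C=C(\C)CCC=C(C)C | starting material
2 | allylmagnesium bromide | C=CC[Mg]Br | starting material
3 | B-allyldiisopinocampheylborane from (+)-α-pinene | C=CCB([C@@H]1C[C@@H]2C[C@H]([C@H]1C)C2(C)C)[C@@H]1C[C@@H]2C[C@H]([C@H]1C)C2(C)C | intermediate (not isolated)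
4 | (4S,5E)-6,10-dimethylundeca-1,5,9-trien-4-yl diisopinocampheylborinate | B([C@@H]1C[C@@H]2C[C@H]([C@H]1C)C2(C)C)([C@@H]1C[C@@H]2C[C@H]([C@H]1C)C2(C)C)O[C@H](/C=C(\C)CCC=C(C)C)CC=C | intermediate (not isolated)
5 | (4S,5E)-6,10-dimethylundeca-1,5,9-trien-4-ol | O[C@H](/C=C(\C)CCC=C(C)C)CC=C | intermediate
6 | (4S,5E)-4-(tert-butyldimethylsilyloxy)-6,10-dimethylundeca-1,5,9-triene | CC(C)(C)[Si](C)(C)O[C@H](/C=C(\C)CCC=C(C)C)CC=C | intermediate
7 | 9-[(4S,5E)-4-(tert-butyldimethylsilyloxy)-6,10-dimethylundeca-5,9-dienyl]-9-borabicyclo[3.3.1]nonane | CC(C)(C)[Si](C)(C)O[C@H](/C=C(\C)CCC=C(C)C)CCCB1C2CCCC1CCC2 | intermediate (not isolated)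
8 | (4S,5E)-4-(tert-butyldimethylsilyloxy)-6,10-dimethylundeca-5,9-dien-1-ol | CC(C)(C)[Si](C)(C)O[C@H](/C=C(\C)CCC=C(C)C)CCCO | intermediate
9 | (4S,5E)-4-(tert-butyldimethylsilyloxy)-6,10-dimethylundeca-5,9-dienal | CC(C)(C)[Si](C)(C)O[C@H](/C=C(\C)CCC=C(C)C)CCC=O | intermediate
10 | 3-bromo-1,1-dimethoxypropane | BrCCC(OC)OC | starting material
11 | 3,3-dimethoxypropylmagnesium bromide | Br[Mg]CCC(OC)OC | intermediate (not isolated)
12 | (7S,8E)-7-(tert-butyldimethylsilyloxy)-1,1-dimethoxy-9,13-dimethyltetradeca-8,12-dien-4-ol, C4 epimers | CC(C)(C)[Si](C)(C)O[C@H](/C=C(\C)CCC=C(C)C)CCC(O)CCC(OC)OC | intermediate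
13 | (7S,8E)-7-(tert-butyldimethylsilyloxy)-1,1-dimethoxy-9,13-dimethyltetradeca-8,12-dien-4-one | CC(C)(C)[Si](C)(C)O[C@H](/C=C(\C)CCC=C(C)C)CCC(=O)CCC(OC)OC | intermediate
14 | ethyl formate | CCOC=O | starting material
15 | 3,5-bis(hydroxymethylene) derivative of ketone 13 | CC(C)(C)[Si](C)(C)O[C@H](/C=C(\C)CCC=C(C)C)CC(=CO)C(=O)C(=CO)CC(OC)OC | intermediate (not isolated)
16 | 3-(2,2-dimethoxyethyl)-5-[(2S,3E)-2-(tert-butyldimethylsilyloxy)-4,8-dimethylnona-3,7-dienyl]-4H-pyran-4-one | CC(C)(C)[Si](C)(C)O[C@H](/C=C(\C)CCC=C(C)C)CC1=COC=C(CC(OC)OC)C1=O | intermediate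
17 | 2-{4-oxo-5-[(2S,3E)-2-(tert-butyldimethylsilyloxy)-4,8-dimethylnona-3,7-dienyl]-4H-pyran-3-yl}acetaldehyde | CC(C)(C)[Si](C)(C)O[C@H](/C=C(\C)CCC=C(C)C)CC1=COC=C(CC=O)C1=O | intermediate
18 | 3-[2-(triisopropylsilyloxy)vinyl]-5-[(2S,3E)-2-(tert-butyldimethylsilyloxy)-4,8-dimethylnona-3,7-dienyl]-4H-pyran-4-one, E/Z at the enol ether | CC(C)(C)[Si](C)(C)O[C@H](/C=C(\C)CCC=C(C)C)CC1=COC=C(C=CO[Si](C(C)C)(C(C)C)C(C)C)C1=O | intermediate
19 | (Z)-1-bromo-2-ethoxyethene | Br/C=C\OCC | starting material
20 | (Z)-2-ethoxyvinyllithium | [Li]/C=C\OCC | intermediate (not isolated)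
21 | 4-[(Z)-2-ethoxyvinyl]-3-[2-(triisopropylsilyloxy)vinyl]-5-[(2S,3E)-2-(tert-butyldimethylsilyloxy)-4,8-dimethylnona-3,7-dienyl]-4H-pyran-4-ol, C4a epimers | CC(C)(C)[Si](C)(C)O[C@H](/C=C(\C)CCC=C(C)C)CC1=COC=C(C=CO[Si](C(C)C)(C(C)C)C(C)C)C1(O)/C=C\OCC | intermediate (key-step precursor)
22 | O-trimethylsilyl ether of 21 | CC(C)(C)[Si](C)(C)O[C@H](/C=C(\C)CCC=C(C)C)CC1=COC=C(C=CO[Si](C(C)C)(C(C)C)C(C)C)C1(O[Si](C)(C)C)/C=C\OCC | intermediate (not isolated)
23 | 4-(2-ethoxyvinyl)-3-[2-(triisopropylsilyloxy)vinyl]-5-[(2S,3E)-2-(tert-butyldimethylsilyloxy)-4,8-dimethylnona-3,7-dienyl]pyrylium triflate | CC(C)(C)[Si](C)(C)O[C@H](/C=C(\C)CCC=C(C)C)Cc1c[o+]cc(C=CO[Si](C(C)C)(C(C)C)C(C)C)c1/C=C\OCC.[O-]S(=O)(=O)C(F)(F)F | intermediate (not isolated)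
24 | 6-ethoxy-4-[(2S,3E)-2-(tert-butyldimethylsilyloxy)-4,8-dimethylnona-3,7-dienyl]-6,7-dihydrocyclopenta[c]pyran-7-carbaldehyde, C6/C7 isomers | CC(C)(C)[Si](C)(C)O[C@H](/C=C(\C)CCC=C(C)C)CC1=COC=C2C(C=O)C(OCC)C=C12 | intermediate (not isolated)
25 | 4-[(2S,3E)-2-(tert-butyldimethylsilyloxy)-4,8-dimethylnona-3,7-dienyl]cyclopenta[c]pyran-7-carbaldehyde | CC(C)(C)[Si](C)(C)O[C@H](/C=C(\C)CCC=C(C)C)Cc1cocc2c(C=O)ccc1-2 | intermediate (key-step product)
26 | 4-[(2S,3E)-2-hydroxy-4,8-dimethylnona-3,7-dienyl]cyclopenta[c]pyran-7-carbaldehyde | O[C@H](/C=C(\C)CCC=C(C)C)Cc1cocc2c(C=O)ccc1-2 | intermediate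
27 | (2S,3E)-1-(7-formylcyclopenta[c]pyran-4-yl)-4,8-dimethylnona-3,7-dien-2-yl acetate (CNP0325919.1) | CC(=O)O[C@H](/C=C(\C)CCC=C(C)C)Cc1cocc2c(C=O)ccc1-2 | target

**Step count**
Total steps: 13. Longest linear sequence: 13 (1 to 27).

**Steps most likely to fail**

Step 11. The donor-stabilised pyrylium ion may be too weak an electrophile at C6, or the enol ether on the cationic ring too poor a nucleophile. Ring closure would then lag behind hydrolysis at the quench or behind ionisation of the allylic silyl ether.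

The fallback closes the same bond stepwise by known reactions. It sets out from 16 and returns at 25.
- Pyranone 16 is treated with 20, as in step 10, to give the 3-(2,2-dimethoxyethyl)-4-[(Z)-2-ethoxyvinyl]-4H-pyran-4-ol F1.
- Dilute aqueous oxalic acid in THF converts the ethoxyvinyl carbinol into the enal, as is well established, and also hydrolyses the acetal. This gives the (4H-pyran-4-ylidene)acetaldehyde bearing the acetaldehyde arm, dialdehyde F2.
- Dibenzylammonium trifluoroacetate in toluene then brings about the intramolecular aldol condensation of this 1,6-dialdehyde, the reaction type that turns hexanedial into cyclopentene-1-carbaldehyde.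
- Only the C7 methylene can enolise, so the regiochemistry is unchanged, and loss of water gives 25.

Step 10. The basic vinyllithium may deprotonate the unsubstituted C1–H or C3–H positions of the pyranone, or add in a conjugate sense with ring opening. The carbinol may also lose water during isolation.

The fallback is the Arens–van Dorp sequence. It sets out from 18 and returns at 21.
- Ethoxyacetylene and n-BuLi give lithium ethoxyacetylide F3, which is much less basic and sterically slimmer.
- F3 adds to the carbonyl of 18 to give the 4-(ethoxyethynyl)-4H-pyran-4-ol F4.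
- Semihydrogenation of F4 with H2 over Pd on CaCO3 poisoned with Pb(OAc)2, with quinoline present, delivers the cis enol ether 21.

Step 7. The second formylation may stall at the monoformyl enolate, the ketone may self-condense, or the enol of 15 may be intercepted by the neighbouring acetal during the acid treatment.

The fallback avoids enolate chemistry. It sets out from 13 and returns at 16.
- Ketone 13 is heated with excess tert-butoxybis(dimethylamino)methane (Bredereck's reagent) to give the 3,5-bis(dimethylaminomethylene) ketone F5.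
- Aqueous acetic acid hydrolyses F5 and cyclises it to pyranone 16 with loss of dimethylamine.

**Further compounds**
F1 | step 11 | 3-(2,2-dimethoxyethyl)-4-[(Z)-2-ethoxyvinyl]-5-[(2S,3E)-2-(tert-butyldimethylsilyloxy)-4,8-dimethylnona-3,7-dienyl]-4H-pyran-4-ol | CC(C)(C)[Si](C)(C)O[C@H](/C=C(\C)CCC=C(C)C)CC1=COC=C(CC(OC)OC)C1(O)/C=C\OCC
F2 | step 11 | 2-{4-(2-oxoethylidene)-5-[(2S,3E)-2-(tert-butyldimethylsilyloxy)-4,8-dimethylnona-3,7-dienyl]-4H-pyran-3-yl}acetaldehyde | CC(C)(C)[Si](C)(C)O[C@H](/C=C(\C)CCC=C(C)C)CC1=COC=C(CC=O)C1=CC=O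
F3 | step 10 | lithium ethoxyacetylide | [Li]C#COCC
F4 | step 10 | 4-(ethoxyethynyl)-3-[2-(triisopropylsilyloxy)vinyl]-5-[(2S,3E)-2-(tert-butyldimethylsilyloxy)-4,8-dimethylnona-3,7-dienyl]-4H-pyran-4-ol | CC(C)(C)[Si](C)(C)O[C@H](/C=C(\C)CCC=C(C)C)CC1=COC=C(C=CO[Si](C(C)C)(C(C)C)C(C)C)C1(O)C#COCC
F5 | step 7 | (7S,8E)-7-(tert-butyldimethylsilyloxy)-3,5-bis(dimethylaminomethylene)-1,1-dimethoxy-9,13-dimethyltetradeca-8,12-dien-4-one | CC(C)(C)[Si](C)(C)O[C@H](/C=C(\C)CCC=C(C)C)CC(=CN(C)C)C(=O)C(=CN(C)C)CC(OC)OC
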